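Eremophilane numbering (C1–C15) is used in the discussion: ring A is C1–C2–C3–C4–C5–C10, ring B is C5–C6–C7–C8–C9–C10, C14 is the methyl on C5 and C15 the methyl on C4. Systematic names use naphthalene locants.

## Analysis of the target

Target 19 is an eremophilane, a trans-fused decalin with seven stereocentres (3R,4R,5R,7S,8R,9S,10R). In the chair–chair conformer the C5 methyl is axial, while the C3 ester, C4 methyl, C7 isopropenyl and C9 ester are equatorial. The only axial heteroatom is the free C8 hydroxyl, which is cis to both of its neighbours and is the contra-thermodynamic centre of the molecule. The cis methyl groups on C4 and on quaternary C5 are the classical eremophilane problem. Sensitive groups are the two (Z)-enoates (Z to E isomerisation, conjugate addition), the free hydroxyl next to an ester (acyl migration) and the isopropenyl group (acid, and competition in any alkene oxidation or hydroboration). Three oxygens have to be told apart: O3 and O9 acylated, O8 free. The feature that the route exploits sits in ring B: the C7 isopropenyl group and the C8 hydroxyl form a homoallylic alcohol (C12=C11–C7–C8–OH), the retron of an intramolecular carbonyl-ene reaction. Cutting C7–C8 therefore opens ring B to a prenyl group on C5 and an oxygenated two-carbon aldehyde arm on C10.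

## Retrosynthetic reasoning

**Ester geometry.** 19 is traced back to the bis(ynoate) 18. A semi-hydrogenation as the last step creates both Z alkenes after all basic and nucleophilic steps are over. 18 comes from triol 16 and acid 17 by acylation of the two equatorial hydroxyls.

**C8 carbinol.** Triol 16 comes from 15, and 15 from ketone 14 by hydride attack from the equatorial direction. Setting C8 by reduction means that the ring closure does not have to control it: any mixture of C8 epimers converges at 14.

**Ring B, C7–C8 bond (key disconnection).** Ketone 14 comes from the homoallylic alcohol 13, and 13 from the monocyclic aldehyde 12 by a carbonyl-ene cyclisation. This cut removes ring B, the C7 stereocentre and the isopropenyl group at once. The forward reaction has to close a six-membered ring between an aldehyde carbon and the inner carbon of a prenyl group held trans-diequatorial on ring A.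

**C9 oxygen.** 12 comes from aldehyde 11 by α-oxygenation of the aldehyde. The cut is made here because C9 is the α-carbon of the aldehyde needed for the ene step, so a catalyst can set it independently of the ring.

**C10 and the two-carbon arm.** 11 comes from enal 10 by conjugate reduction, and 10 from ketone 7 and the two-carbon reagent 8. C10 is created by hydride delivery to an exocyclic alkene next to the quaternary centre, where the axial C5 methyl differentiates the faces, and the resulting centre is not epimerisable.

**C4, C5 and the prenyl group.** 7 comes from enone 4, a methyl nucleophile and bromide 5 in one conjugate addition/alkylation. The silyloxy group on C3 directs the methyl to C4 (trans), and the C4 methyl directs the prenyl group to C5 (trans). This yields the cis-dimethyl pattern and the quaternary centre from a single stereocentre.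

**Ring A.** 4 comes from aldehyde 1 and enone 2 by an amine-catalysed Michael addition (via 3) and aldol condensation. This is the only step in which absolute configuration is introduced from an achiral pair of building blocks.

## Alternatives that were turned down

Alternative 1: (textbook) Robinson annulation of ring B onto ring A, forming C5–C6 by Michael addition and C9=C10 by aldol condensation. Forward key step: enolate 6 adds to but-3-en-2-one A1 and the adduct is condensed to octalone A2. The C11–C13 unit would then be added at C7 by aldol condensation to give dienone A3. It was turned down because the annulation delivers ring B as a flat 8-oxo-9(10)-ene and sets no stereocentre beyond C5. C7, C8, C9 and C10 would all have to be made afterwards by redox steps on one ketone flanked by two enolisable positions. The isopropenyl group would come from contra-thermodynamic deconjugation of an isopropylidene ketone, C10 from a dissolving-metal reduction, and C9 from an enolate oxidation. This costs at least six more steps than the chosen route.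

Alternative 2: (biomimetic skeletal rearrangement) formation of the C5–C14 bond by a 1,2-methyl shift from C10 in a eudesmane. Forward sequence: Robinson annulation of dihydrocarvone A4 with 2 gives enone A5. Reduction and hydroxyl-directed epoxidation give epoxy alcohol A6. Lewis acid opens the epoxide at C5, the C10 methyl migrates anti to the breaking C–O bond (Westphalen-type), and proton loss gives diol A7. It was turned down for four reasons:
- The only trigger that makes the shift concerted, the 4,5-epoxide, leaves a tertiary hydroxyl on C4 that must then be removed with stereocontrol.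
- A C5 cation that already carries H on C4 would instead lose a proton to the 4-ene or 5-ene faster than the methyl migrates.
- The isopropenyl group is exposed to the acid.
- The C10 cation ends as an alkene mixture, and both ring-B oxygens would still have to be introduced in the presence of the isopropenyl alkene.

Alternative 3: (dearomatisation and sigmatropic rearrangement) formation of C5–C6 by an anionic oxy-Cope rearrangement, with C8/C9 and the C4/C5 dimethyl unit taken from an arene. Forward sequence: phenol A8 is oxidised in methanol to the masked o-benzoquinone A9, which is trapped by an ethylene equivalent to give bicyclo[2.2.2]octenone A10. Vinyl addition and anionic oxy-Cope rearrangement give the cis-decalin A11. This reaches the skeleton in three steps, but it was turned down for five reasons: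
- The cycloaddition gives a racemate, so a resolution would be needed.
- The ethylene equivalent adds a group that must be removed.
- The ring fusion is cis and must be epimerised through a C9 ketone.
- That C9 ketone would then have to be reduced to the equatorial alcohol by hydride attack syn to the axial C5 methyl, against the steric bias.
- The C3 hydroxyl would need a hydroboration that competes with the isopropenyl group.

Key step: step 6

Assumption: both aminocatalysts (steps 1 and 5) are taken to induce in the sense established for unbranched alkyl aldehydes; if the α-silyloxy group or the bulky ring reversed this, the enantiomeric catalyst would be used.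

## Route

Step 1
Reactants: 1 (tert-butyldimethylsilyloxy)acetaldehyde; 2 pent-1-en-3-one
Product: 4 (4R)-4-[(tert-butyldimethylsilyl)oxy]-2-methylcyclohex-2-en-1-one, via keto-aldehyde 3 (not isolated)
Conditions: (S)-2-[diphenyl(trimethylsilyloxy)methyl]pyrrolidine (10 mol %), PhCO2H (10 mol %), CH2Cl2, 0 °C; then p-TsOH·H2O (30 mol %), 25 °C
Reagents that add atoms: none
Why: Enamine-catalysed Michael addition of 1 to 2 followed by acid-mediated intramolecular aldol condensation (a Robinson-type annulation); the bulky group of the catalyst shields one enamine face so that C3 (eremophilane numbering) should be set as R, and only the ethyl-side enol of 3 can close a six-membered ring.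

Step 2
Reactants: 4; 5 1-bromo-3-methylbut-2-ene
Product: 7 (2R,3R,4R)-4-[(tert-butyldimethylsilyl)oxy]-2,3-dimethyl-2-(3-methylbut-2-en-1-yl)cyclohexan-1-one, via lithium enolate 6 (not isolated)
Conditions: Me2CuLi (from MeLi, CuI), Et2O, −78 → −30 °C; then 5, HMPA, THF, −30 → 20 °C
Reagents that add atoms: lithium dimethylcuprate, [Li+].C[Cu-]C
Why: Conjugate addition/enolate alkylation; the cuprate should add to C4 anti to the neighbouring silyloxy group (3,4-trans) and the regiodefined enolate 6 should be C-alkylated anti to the new pseudo-axial C4 methyl, which makes the C4/C5 methyls cis and sets the quaternary centre.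

Step 3
Reactants: 7; 8 (Z)-1-bromo-2-ethoxyethene
Product: 10 (2E)-2-[(2R,3R,4R)-4-[(tert-butyldimethylsilyl)oxy]-2,3-dimethyl-2-(3-methylbut-2-en-1-yl)cyclohexylidene]acetaldehyde, via allylic alcohol 9 (not isolated)
Conditions: 8, n-BuLi, THF, −78 °C; then 7, −78 → 0 °C; then 1 M HCl, THF, 20 °C
Reagents that add atoms: water, O
Why: 1,2-Addition of the alkenyllithium gives 9, whose enol ether is hydrolysed with loss of the tertiary hydroxyl (allylic transposition/dehydration) to the conjugated aldehyde, a two-carbon homologation that brings in C9 and C8; no stereocentre is formed because C10 becomes sp2.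

Step 4
Reactants: 10
Product: 11 2-[(1S,2S,3R,4R)-4-[(tert-butyldimethylsilyl)oxy]-2,3-dimethyl-2-(3-methylbut-2-en-1-yl)cyclohexyl]acetaldehyde
Conditions: [(Ph3P)CuH]6, H2O, toluene, 20 °C
Reagents that add atoms: none
Why: Copper hydride 1,4-reduction of the β,β-disubstituted enal; hydride should reach C10 from the face opposite the axial C5 methyl (axial attack), which places the acetaldehyde arm equatorial and trans to the C5–C6 bond, the future trans ring fusion, and leaves the isolated alkene and silyl ether untouched.

Step 5
Reactants: 11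
Product: 12 (1S)-1-[(1R,2R,3R,4R)-4-[(tert-butyldimethylsilyl)oxy]-2,3-dimethyl-2-(3-methylbut-2-en-1-yl)cyclohexyl]-2-oxoethyl benzoate
Conditions: (S)-2-(triphenylmethyl)pyrrolidine (10 mol %), dibenzoyl peroxide, hydroquinone (10 mol %), THF, 0 °C
Reagents that add atoms: dibenzoyl peroxide, O=C(OOC(=O)c1ccccc1)c1ccccc1
Why: Enamine-catalysed α-benzoyloxylation of an aldehyde; the trityl group blocks one enamine face so that C9 (S) should be set by the catalyst and not by the ring, and the peroxide oxidises only the enamine carbon.

Step 6
Reactants: 12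
Product: 13 (1S,2S,3S,4aR,5R,6R,8aR)-6-[(tert-butyldimethylsilyl)oxy]-2-hydroxy-4a,5-dimethyl-3-(prop-1-en-2-yl)decahydronaphthalen-1-yl benzoate
Conditions: Me2AlCl (1.5 equiv), CH2Cl2, −78 → −40 °C
Reagents that add atoms: none
Why: Me2AlCl activates the aldehyde of 12 and the inner alkene carbon C7 attacks C8 through a chair-like six-membered transition state while charge builds at the tertiary carbon C11; a hydrogen of a C11 methyl then passes to oxygen (ene reaction, concerted or stepwise), which unveils the isopropenyl group and the C8 carbinol in one operation, and the aluminium alkoxide loses methane so that no proton acid remains to isomerise the new alkene. The closest known reaction type is the Lewis-acid-promoted type-one intramolecular carbonyl-ene cyclisation of citronellal to isopulegol, here applied to an α-acyloxy aldehyde. Ring B (C5–C6–C7–C8–C9–C10) closes in a six-membered mode that is exo to the C7=C11 double bond, and no other ring forms. Because the two arms (C5–C6 and C10–C9) sit trans-diequatorial on ring A, the only unstrained transition state is the chair that gives the trans-decalin. C7 is controlled by this chair: an axial C11 would be 1,3-diaxial to the axial C5 methyl, so the isopropenyl group should end up equatorial and trans to that methyl (7S). C8 should form mainly with the hydroxyl equatorial (13, isopulegol-type) beside some axial epimer (identical to 15); this selectivity is not needed, since both are oxidised to 14 in step 7 and C8 is reset in step 8. The step does need bond formation at C7 and not C11 (secured by the tertiary cation character at C11), proton loss from a methyl and not from C7 (secured by the cyclic hydrogen transfer to oxygen), and survival of the benzoate, the silyl ether and C9 (secured by the low temperature and the aprotic Lewis acid).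

Step 7
Reactants: 13
Product: 14 (1S,3S,4aR,5R,6R,8aR)-6-[(tert-butyldimethylsilyl)oxy]-4a,5-dimethyl-2-oxo-3-(prop-1-en-2-yl)decahydronaphthalen-1-yl benzoate
Conditions: DMP, pyridine, CH2Cl2, 0 → 20 °C
Reagents that add atoms: none
Why: Dess–Martin oxidation should convert both C8 epimers (13 and any 15) into the same ketone, a stereoconvergent step; under buffered conditions the α-benzoyloxy centre C9 and the α-allylic centre C7 keep their equatorial, thermodynamically preferred configurations.

Step 8
Reactants: 14
Product: 15 (1S,2R,3S,4aR,5R,6R,8aR)-6-[(tert-butyldimethylsilyl)oxy]-2-hydroxy-4a,5-dimethyl-3-(prop-1-en-2-yl)decahydronaphthalen-1-yl benzoate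
Conditions: Li[HB(s-Bu)3], THF, −78 °C; AcOH quench
Reagents that add atoms: none
Why: The bulky trialkylborohydride should attack the cyclohexanone from the equatorial direction (the axial path is blocked by the axial hydrogens on C6 and C10), giving the axial 8R alcohol cis to both equatorial neighbours, as in the reduction of isopulegone to neoisopulegol; the low temperature spares the benzoate.

Step 9
Reactants: 15
Product: 16 (1S,2R,3S,4aR,5R,6R,8aR)-4a,5-dimethyl-3-(prop-1-en-2-yl)decahydronaphthalene-1,2,6-triol
Conditions: K2CO3 (cat.), MeOH, 20 °C; then HF·pyridine, THF, 0 → 20 °C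
Reagents that add atoms: none
Why: Base-catalysed transesterification removes the benzoate (including any that migrated to O8) and fluoride cleaves the silyl ether; neither reagent touches the isopropenyl group or a stereocentre.

Step 10
Reactants: 16; 17 hex-2-ynoic acid
Product: 18 (1S,2R,3S,4aR,5R,6R,8aR)-2-hydroxy-4a,5-dimethyl-3-(prop-1-en-2-yl)decahydronaphthalene-1,6-diyl bis(hex-2-ynoate)
Conditions: 17 (2.2 equiv), DCC, DMAP (cat.), CH2Cl2, −20 → 0 °C
Reagents that add atoms: none
Why: Steglich esterification; the two equatorial secondary hydroxyls (O3, O9) should be acylated while the axial O8 hydroxyl, flanked by the isopropenyl group and the new C9 ester, reacts much more slowly, and an alkynoate has no alkene geometry that could be lost during acylation.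

Step 11
Reactants: 18
Product: 19 (1S,2R,3S,4aR,5R,6R,8aR)-2-hydroxy-4a,5-dimethyl-3-(prop-1-en-2-yl)decahydronaphthalene-1,6-diyl bis[(2Z)-hex-2-enoate]
Conditions: H2 (1 atm), Pd/CaCO3 poisoned with Pb(OAc)2, quinoline, EtOAc, 20 °C
Reagents that add atoms: none
Why: Semi-hydrogenation of both ynoates on lead-poisoned palladium adds H2 syn and stops at the alkene, so both (Z)-enoates are set at the very end; the 1,1-disubstituted isopropenyl group should not be reduced on the poisoned catalyst.

## Compound list

1 | (tert-butyldimethylsilyloxy)acetaldehyde | CC(C)(C)[Si](C)(C)OCC=O | starting material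
2 | pent-1-en-3-one | CCC(=O)C=C | starting material
3 | (2R)-2-[(tert-butyldimethylsilyl)oxy]-5-oxoheptanal | O=C[C@H](O[Si](C)(C)C(C)(C)C)CCC(=O)CC | intermediate (not isolated)
4 | (4R)-4-[(tert-butyldimethylsilyl)oxy]-2-methylcyclohex-2-en-1-one | O=C1C(C)=C[C@H](O[Si](C)(C)C(C)(C)C)CC1 | intermediate
5 | 1-bromo-3-methylbut-2-ene | CC(C)=CCBr | starting material
6 | lithium (3R,4R)-4-[(tert-butyldimethylsilyl)oxy]-2,3-dimethylcyclohex-1-en-1-olate | [Li+].[O-]C1=C(C)[C@@H](C)[C@H](O[Si](C)(C)C(C)(C)C)CC1 | intermediate (not isolated)
7 | (2R,3R,4R)-4-[(tert-butyldimethylsilyl)oxy]-2,3-dimethyl-2-(3-methylbut-2-en-1-yl)cyclohexan-1-one | CC(C)=CC[C@]1(C)[C@@H](C)[C@H](O[Si](C)(C)C(C)(C)C)CCC1=O | intermediate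
8 | (Z)-1-bromo-2-ethoxyethene | CCO/C=C\Br | starting material
9 | (1S,2R,3R,4R)-4-[(tert-butyldimethylsilyl)oxy]-1-[(Z)-2-ethoxyethenyl]-2,3-dimethyl-2-(3-methylbut-2-en-1-yl)cyclohexan-1-ol (configuration at C1 of no consequence) | CC(C)=CC[C@]1(C)[C@@H](C)[C@H](O[Si](C)(C)C(C)(C)C)CC[C@]1(O)/C=C\OCC | intermediate (not isolated)
10 | (2E)-2-[(2R,3R,4R)-4-[(tert-butyldimethylsilyl)oxy]-2,3-dimethyl-2-(3-methylbut-2-en-1-yl)cyclohexylidene]acetaldehyde | CC(C)=CC[C@]1(C)[C@@H](C)[C@H](O[Si](C)(C)C(C)(C)C)CC/C1=C\C=O | intermediate
11 | 2-[(1S,2S,3R,4R)-4-[(tert-butyldimethylsilyl)oxy]-2,3-dimethyl-2-(3-methylbut-2-en-1-yl)cyclohexyl]acetaldehyde | CC(C)=CC[C@]1(C)[C@@H](C)[C@H](O[Si](C)(C)C(C)(C)C)CC[C@H]1CC=O | intermediate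
12 | (1S)-1-[(1R,2R,3R,4R)-4-[(tert-butyldimethylsilyl)oxy]-2,3-dimethyl-2-(3-methylbut-2-en-1-yl)cyclohexyl]-2-oxoethyl benzoate | CC(C)=CC[C@]1(C)[C@@H](C)[C@H](O[Si](C)(C)C(C)(C)C)CC[C@H]1[C@H](OC(=O)c2ccccc2)C=O | intermediate
13 | (1S,2S,3S,4aR,5R,6R,8aR)-6-[(tert-butyldimethylsilyl)oxy]-2-hydroxy-4a,5-dimethyl-3-(prop-1-en-2-yl)decahydronaphthalen-1-yl benzoate | C=C(C)[C@@H]1C[C@]2(C)[C@@H](C)[C@H](O[Si](C)(C)C(C)(C)C)CC[C@H]2[C@H](OC(=O)c3ccccc3)[C@H]1O | intermediate
14 | (1S,3S,4aR,5R,6R,8aR)-6-[(tert-butyldimethylsilyl)oxy]-4a,5-dimethyl-2-oxo-3-(prop-1-en-2-yl)decahydronaphthalen-1-yl benzoate | C=C(C)[C@@H]1C[C@]2(C)[C@@H](C)[C@H](O[Si](C)(C)C(C)(C)C)CC[C@H]2[C@H](OC(=O)c3ccccc3)C1=O | intermediate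
15 | (1S,2R,3S,4aR,5R,6R,8aR)-6-[(tert-butyldimethylsilyl)oxy]-2-hydroxy-4a,5-dimethyl-3-(prop-1-en-2-yl)decahydronaphthalen-1-yl benzoate | C=C(C)[C@@H]1C[C@]2(C)[C@@H](C)[C@H](O[Si](C)(C)C(C)(C)C)CC[C@H]2[C@H](OC(=O)c3ccccc3)[C@@H]1O | intermediate
16 | (1S,2R,3S,4aR,5R,6R,8aR)-4a,5-dimethyl-3-(prop-1-en-2-yl)decahydronaphthalene-1,2,6-triol | C=C(C)[C@@H]1C[C@]2(C)[C@@H](C)[C@H](O)CC[C@H]2[C@H](O)[C@@H]1O | intermediate
17 | hex-2-ynoic acid | CCCC#CC(=O)O | starting material
18 | (1S,2R,3S,4aR,5R,6R,8aR)-2-hydroxy-4a,5-dimethyl-3-(prop-1-en-2-yl)decahydronaphthalene-1,6-diyl bis(hex-2-ynoate) | C=C(C)[C@@H]1C[C@]2(C)[C@@H](C)[C@H](OC(=O)C#CCCC)CC[C@H]2[C@H](OC(=O)C#CCCC)[C@@H]1O | intermediate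
19 | (1S,2R,3S,4aR,5R,6R,8aR)-2-hydroxy-4a,5-dimethyl-3-(prop-1-en-2-yl)decahydronaphthalene-1,6-diyl bis[(2Z)-hex-2-enoate] | C=C(C)[C@@H]1C[C@]2(C)[C@@H](C)[C@H](OC(=O)/C=C\CCC)CC[C@H]2[C@H](OC(=O)/C=C\CCC)[C@@H]1O | target

## Step count and least certain steps

Total step count: 11. Longest linear sequence: 11 steps (1 and 2 to 19).

**Step 6 (key step).** The cationic closure may be diverted: chloride capture at C11, proton loss from C7 to the tetrasubstituted alkene, or participation or ionisation of the α-benzoate. The cause is that the transition state carries positive charge at C11 while a Lewis-acid-bound α-acyloxy aldehyde sits nearby. Fallback (organochromium allylation in place of the cationic ene closure): it sets out from 12 and comes back at 13. SeO2 (cat.)/t-BuOOH in CH2Cl2 would oxidise the (E)-methyl of the prenyl unit to the allylic alcohol F1. Ph3P/NBS at −20 °C would give the allylic bromide F2. CrCl2 in THF (intramolecular Nozaki–Hiyama–Kishi allylation) would form the allylchromium species, which adds to the aldehyde through its γ-carbon C7 and closes ring B with the isopropenyl group in place. This gives 13 together with its C8 epimer 15, and both go on to step 7.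

**Step 1.** Enantiopurity may erode through enolisation of the α-silyloxy aldehyde 3, and the silyloxy group may be eliminated during the acid condensation, because the stereocentre is both α to an aldehyde and later γ to an enone. Fallback (auxiliary-controlled alkylation in place of aminocatalysis): it sets out from 1 and 2 and comes back at 4. 2 would be converted with NaI/TMSCl/ethane-1,2-diol into 2-ethyl-2-(2-iodoethyl)-1,3-dioxolane F3. 1 would be condensed with RAMP or SAMP, using the enantiomer that leads to (2R)-3, to give the hydrazone F4. Deprotonation with LDA and alkylation with F3 would give the alkylated hydrazone F5. Ozonolysis of the C=N bond and mild aqueous acid (loss of the dioxolane) would release 3, which is condensed to 4 as in step 1.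

**Step 2.** Facial selectivity in the alkylation at C5 may be poor, because the silyloxy group on C3 becomes pseudo-axial and 1,3 to the incoming electrophile, and O-alkylation of the hindered enolate may compete. Fallback (catalyst-controlled decarboxylative allylation in place of direct enolate alkylation): it sets out from 4 and comes back at 7. Conjugate addition as in step 2, with trapping of 6 by allyl chloroformate, would give the allyl enol carbonate F6. Pd2(dba)3 with a chiral phosphinooxazoline ligand chosen to reinforce attack anti to the C4 methyl (decarboxylative Tsuji–Trost allylation) would give the allyl ketone F7. Cross-metathesis with 2-methylbut-2-ene (Grubbs second-generation catalyst) would give 7.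

**Step 5.** Diastereocontrol may be poor or enamine formation slow with this bulky aldehyde, and the α-benzoyloxy aldehyde may epimerise on handling, because the catalyst has to override a large neighbouring ring. Fallback (ring closure first, C9 oxygen by enolate oxidation): it sets out from 11 and comes back at 14. ZnBr2 in CH2Cl2 would cyclise 11, a citronellal-type substrate, to the bicyclic alcohol F8. Dess–Martin oxidation would give the ketone F9. LDA at −78 °C (kinetic enolate on the C9 side) followed by 2-(phenylsulfonyl)-3-phenyloxaziridine would give the 9α-hydroxy ketone F10, by equatorial attack because the axial face is blocked by the C5 methyl. BzCl/pyridine would give 14.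

**Step 10.** Site selectivity may be incomplete: O8 may be acylated, or the acyl group may migrate from O9 to O8 under DMAP, because the diol is cis. Fallback (temporary protection of O8): it sets out from 15 and comes back at 18. 4-Methoxybenzyl trichloroacetimidate with La(OTf)3 (cat.) would give the 4-methoxybenzyl ether F11. K2CO3/MeOH and then HF·pyridine would give the diol F12. Acid 17 with DCC/DMAP would give the bis(ynoate) F13. DDQ in wet CH2Cl2 would give 18.

## Further compounds

F1 | step 6 | (1S)-1-[(1R,2R,3R,4R)-4-[(tert-butyldimethylsilyl)oxy]-2-[(2E)-4-hydroxy-3-methylbut-2-en-1-yl]-2,3-dimethylcyclohexyl]-2-oxoethyl benzoate | OC/C(C)=C/C[C@]1(C)[C@@H](C)[C@H](O[Si](C)(C)C(C)(C)C)CC[C@H]1[C@H](OC(=O)c2ccccc2)C=O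
F2 | step 6 | (1S)-1-[(1R,2R,3R,4R)-2-[(2E)-4-bromo-3-methylbut-2-en-1-yl]-4-[(tert-butyldimethylsilyl)oxy]-2,3-dimethylcyclohexyl]-2-oxoethyl benzoate | BrC/C(C)=C/C[C@]1(C)[C@@H](C)[C@H](O[Si](C)(C)C(C)(C)C)CC[C@H]1[C@H](OC(=O)c2ccccc2)C=O
F3 | step 1 | 2-ethyl-2-(2-iodoethyl)-1,3-dioxolane | CCC1(CCI)OCCO1
F4 | step 1 | (E)-2-[(tert-butyldimethylsilyl)oxy]-N-[2-(methoxymethyl)pyrrolidin-1-yl]ethan-1-imine (auxiliary stereochemistry not shown here or in F5) | CC(C)(C)[Si](C)(C)OC/C=N/N1CCCC1COC
F5 | step 1 | (E,2R)-2-[(tert-butyldimethylsilyl)oxy]-4-(2-ethyl-1,3-dioxolan-2-yl)-N-[2-(methoxymethyl)pyrrolidin-1-yl]butan-1-imine | CCC1(CC[C@@H](O[Si](C)(C)C(C)(C)C)/C=N/N2CCCC2COC)OCCO1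
F6 | step 2 | allyl (3R,4R)-4-[(tert-butyldimethylsilyl)oxy]-2,3-dimethylcyclohex-1-en-1-yl carbonate | C=CCOC(=O)OC1=C(C)[C@@H](C)[C@H](O[Si](C)(C)C(C)(C)C)CC1
F7 | step 2 | (2R,3R,4R)-2-allyl-4-[(tert-butyldimethylsilyl)oxy]-2,3-dimethylcyclohexan-1-one | C=CC[C@]1(C)[C@@H](C)[C@H](O[Si](C)(C)C(C)(C)C)CCC1=O
F8 | step 5 | 9-deoxy analogue of 13: trans-fused 6-[(tert-butyldimethylsilyl)oxy]-4a,5-dimethyl-3-(prop-1-en-2-yl)decahydronaphthalen-2-ol with equatorial hydroxyl | C=C(C)[C@@H]1C[C@]2(C)[C@@H](C)[C@H](O[Si](C)(C)C(C)(C)C)CC[C@H]2C[C@H]1O
F9 | step 5 | 9-deoxy analogue of 14: trans-fused 6-[(tert-butyldimethylsilyl)oxy]-4a,5-dimethyl-3-(prop-1-en-2-yl)octahydronaphthalen-2(1H)-one | C=C(C)[C@@H]1C[C@]2(C)[C@@H](C)[C@H](O[Si](C)(C)C(C)(C)C)CC[C@H]2CC1=O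
F10 | step 5 | debenzoyl analogue of 14: the 1-hydroxy-2-ketone with equatorial hydroxyl | C=C(C)[C@@H]1C[C@]2(C)[C@@H](C)[C@H](O[Si](C)(C)C(C)(C)C)CC[C@H]2[C@H](O)C1=O
F11 | step 10 | O8-(4-methoxybenzyl) ether of 15 | C=C(C)[C@@H]1C[C@]2(C)[C@@H](C)[C@H](O[Si](C)(C)C(C)(C)C)CC[C@H]2[C@H](OC(=O)c3ccccc3)[C@@H]1OCc1ccc(OC)cc1
F12 | step 10 | O8-(4-methoxybenzyl) ether of 16 | C=C(C)[C@@H]1C[C@]2(C)[C@@H](C)[C@H](O)CC[C@H]2[C@H](O)[C@@H]1OCc1ccc(OC)cc1
F13 | step 10 | O8-(4-methoxybenzyl) ether of 18 | C=C(C)[C@@H]1C[C@]2(C)[C@@H](C)[C@H](OC(=O)C#CCCC)CC[C@H]2[C@H](OC(=O)C#CCCC)[C@@H]1OCc1ccc(OC)cc1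
A1 | alternative 1 | but-3-en-2-one | C=CC(C)=O
A2 | alternative 1 | (4aR,5R,6R)-6-[(tert-butyldimethylsilyl)oxy]-4a,5-dimethyl-4,4a,5,6,7,8-hexahydronaphthalen-2(3H)-one | O=C1CC[C@]2(C)[C@@H](C)[C@H](O[Si](C)(C)C(C)(C)C)CCC2=C1
A3 | alternative 1 | (4aR,5R,6R)-6-[(tert-butyldimethylsilyl)oxy]-4a,5-dimethyl-3-(propan-2-ylidene)-4,4a,5,6,7,8-hexahydronaphthalen-2(3H)-one | CC(C)=C1C[C@]2(C)[C@@H](C)[C@H](O[Si](C)(C)C(C)(C)C)CCC2=CC1=O
A4 | alternative 2 | (5S)-2-methyl-5-(prop-1-en-2-yl)cyclohexan-1-one | CC1CC[C@H](C(C)=C)CC1=O
A5 | alternative 2 | (4aS,7S)-1,4a-dimethyl-7-(prop-1-en-2-yl)-4,4a,5,6,7,8-hexahydronaphthalen-2(3H)-one | CC1=C2C[C@@H](C(C)=C)CC[C@@]2(C)CCC1=O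
A6 | alternative 2 | the 4,5-epoxy-3-ol of A5 with hydroxyl and epoxide oxygen anti to the C10 methyl | O[C@@H]1CC[C@]2(C)CC[C@H](C(C)=C)C[C@]23O[C@]13C
A7 | alternative 2 | eremophila-9,11-diene-3,4-diol with both hydroxyls anti to the C5 methyl | C=C(C)[C@@H]1C[C@]2(C)[C@](C)(O)[C@H](O)CCC2=CC1
A8 | alternative 3 | 2-methoxy-4,5-dimethylphenol | COc1cc(C)c(C)cc1O
A9 | alternative 3 | 6,6-dimethoxy-3,4-dimethylcyclohexa-2,4-dien-1-one | O=C1C=C(C)C(C)=CC1(OC)OC
A10 | alternative 3 | 3,3-dimethoxy-5,6-dimethylbicyclo[2.2.2]oct-5-en-2-one (racemate) | O=C1C2CCC(C(C)=C2C)C1(OC)OC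
A11 | alternative 3 | cis-fused 1,1-dimethoxy-4a,5-dimethyl-3,4,4a,7,8,8a-hexahydronaphthalen-2(1H)-one (racemate, one enantiomer drawn) | COC1(OC)C(=O)CC[C@]2(C)C(C)=CCC[C@H]12
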